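The target in both earlier runs climbs steeply and then sits on a level, and that level is what we reckon with.

all flasks: starting material 0.30 M
- theta: protic impurity 0.069 M; run made earlier
- zeta: protic impurity 0.20 M; run made earlier
- dusk: protic impurity 0.270 M; time 15 h
- spring: protic impurity 0.0900 M; time 15 h

| run | time / h | target / % |
|---|---|---|
| theta | 4.00 | 48.2 |
| theta | 8.00 | 56.3 |
| theta | 12.0 | 54.5 |
| theta | 15.0 | 55.4 |
| zeta | 4.00 | 46.8 |
| zeta | 8.00 | 51.2 |
| zeta | 12.0 | 51.1 |
| zeta | 15.0 | 50.9 |

(standard deviation of a reading: 1 percentage point)

* which of the two there is more of at the end, dusk (target / isomer of the product)
* which of the two there is more of at the end, spring (target / isomer of the product)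
* target at the end, in percent of the starting material charged, dusk
* target at the end, in percent of the starting material charged, spring

1. Slope. In the theta run the target reaches 48.2% by 4.00 h, a chord of 0.121 h⁻¹ of the charge.

2. Level. From 8.00 h on, the readings stay within their scatter of 1 percentage point. Their means read 55.4% for theta and 51.1% for zeta.

3. Knee. An exponential rise to theta's level gives a time constant of 1.96 h, which puts the knee, 3 constants on, near 5.88 h. That is earlier than 15 h, so we take dusk and spring, charged alike in starting material, to stand on their levels by then.

4. Rule. We take the protic impurity as a competitor for the starting material, with [protic impurity] held near its charge (pseudo-first-order). With the charge of starting material held, the level then falls as 1/(1 + b[protic impurity]), where b, the selectivity factor, is the pull of the impurity per unit concentration against the main route. The two levels read b = 0.678 L mol⁻¹. The share of the charge taken by the impurity is b[protic impurity]/(1 + b[protic impurity]).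

5. Dusk. Our level is 49.0% and the share 15.5%, which leaves 35.5% for everything else, less than the target.

6. Spring. Our level is 54.7% and the share 5.75%, which leaves 39.6%, again less than the target. We count the isomer of the product inside each remainder, and each remainder is smaller than either target level, so we name the target in both flasks.

The forecast gives 48.8% for dusk and 54.6% for spring, close to our levels but not the same numbers. It takes the balance as isomer, “formed by a parallel route that the protic impurity promotes”, and so names the isomer of the product for dusk and the target for spring.

Dusk ends with 47.9% target against 6.26% isomer of the product, spring with 54.3% against 7.04%.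

    starting material → intermediate (k = 2.10 × 10⁻⁴ s⁻¹)
    intermediate ⇌ target (K = 2.60, k = 1.60 × 10⁻⁴ s⁻¹)
    intermediate ⇌ isomer of the product (K = 22.0, k = 5.40 × 10⁻⁶ s⁻¹)
    2 starting material → self-condensation product (k = 1.70 × 10⁻⁵ L mol⁻¹ s⁻¹)
    starting material + protic impurity → quenched substrate (k = 2.10 × 10⁻⁴ L mol⁻¹ s⁻¹)
    starting material ⇌ dormant form (K = 6.30, k = 3.10 × 10⁻⁵ s⁻¹)

At the end dusk shows quenched substrate at 17.5% where our share gave 15.5%, and spring shows 6.53% where it gave 5.75%. The isomer of the product in dusk stays below our remainder of 35.5%. The neighbouring flask is dusk read at 40 h. The factor contains no time, so the reckoning gives that flask the same share and the same level, 49.0%. That flask shows quenched substrate at 18.0%, target at 43.6%, and isomer of the product at 14.4%.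

All runs are simulated on assumed constants; scatter was added.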